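**Plan**

- Retrosynthetic cuts: the two epoxide C–O bonds (back to an E-trisubstituted alkene), the aryl ether O–CH2 bond (back to the hydroxycoumarin), the exocyclic C2=CH2 bond, the lactone ring oxygen, and the C4–CH2 side-chain bond.
- Enabling feature: the lactone carbons C1 (carbonyl), C2, C3 and C4 (CH–O) are a four-carbon chain closed only through the ring oxygen. Removing that oxygen leaves a 2-substituted cyclobutanone, which is strained enough to take up oxygen next to its substituted carbon.
- Forward order: prenol is turned into a silyl-protected (E)-allylic bromide and joined to cyclobutanone through its SAMP hydrazone. Ring expansion gives the oxolanone, the only ring built in the route, which is then α-methylenated. The coumarin, bought as the intact bicycle, is attached by etherification, and the epoxide is closed last.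
- Stereochemistry: C4 comes from the auxiliary-controlled alkylation and is carried through the ring expansion with retention. The epoxide configuration comes from the E-alkene geometry (allylic oxidation of the E-methyl group) and a reagent-controlled Shi epoxidation.
- The aryl ether is formed late so that the coumarin never meets the lithium azaenolate or the lactone enolate.

Key step: step 7

**Remarks on the chemistry**

- 7-Hydroxy-8-methoxycoumarin and the D-fructose-derived Shi ketone are assumed to be purchasable.
- The CIP descriptor at the lactone CH–O carbon reads S up to the Mannich base, R in every α-methylene lactone that still carries the alkene side chain, and S again in the target. The spatial arrangement never changes; only the ranking of the ring and side-chain branches does.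

**Route**

Step 1
Reactants: 1 3-methylbut-2-en-1-ol
Product: 2 tert-butyl[(3-methylbut-2-en-1-yl)oxy]diphenylsilane
Conditions: TBDPSCl, imidazole, CH2Cl2, 0 °C → rt
Reagents that add atoms: tert-butyl(chloro)diphenylsilane, CC(C)(C)[Si](Cl)(c1ccccc1)c1ccccc1
Why: Imidazole-promoted silylation of a primary alcohol (silyl ether protection) is reliable, and the tert-butyldiphenylsilyl group should survive the selenium oxidation, the lithium amide, the oxalic acid hydrolysis and the peroxide of the later steps.

Step 2
Reactants: 2 tert-butyl[(3-methylbut-2-en-1-yl)oxy]diphenylsilane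
Product: 3 (2E)-4-[(tert-butyldiphenylsilyl)oxy]-2-methylbut-2-en-1-ol
Conditions: SeO2 (cat.), t-BuOOH, salicylic acid (cat.), CH2Cl2, rt
Reagents that add atoms: tert-butyl hydroperoxide, CC(C)(C)OO (its oxygen is relayed by the catalyst selenium dioxide, O=[Se]=O)
Why: Riley allylic oxidation in its catalytic form (ene reaction then [2,3]-sigmatropic shift) is known to hydroxylate the (E)-methyl group of prenyl ethers, so the E geometry of the trisubstituted alkene needed for the epoxide is fixed here.

Step 3
Reactants: 3 (2E)-4-[(tert-butyldiphenylsilyl)oxy]-2-methylbut-2-en-1-ol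
Product: 4 {[(2E)-4-bromo-3-methylbut-2-en-1-yl]oxy}(tert-butyl)diphenylsilane
Conditions: CBr4, PPh3, CH2Cl2, 0 °C
Reagents that add atoms: carbon tetrabromide, BrC(Br)(Br)Br
Why: The Appel reaction should convert the primary allylic alcohol into the bromide under neutral conditions, without allylic transposition, E/Z isomerisation or loss of the silyl ether.

Step 4
Reactants: 5 cyclobutanone
Product: 6 (2S)-N-cyclobutylidene-2-(methoxymethyl)pyrrolidin-1-amine
Conditions: SAMP, 4 Å molecular sieves, CH2Cl2, rt
Reagents that add atoms: (S)-1-amino-2-(methoxymethyl)pyrrolidine (SAMP), COC[C@@H]1CCCN1N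
Why: Hydrazone formation between the strained, electrophilic ketone and the Enders hydrazine should go to completion once water is removed, and the symmetrical ketone gives a single hydrazone.

Step 5
Reactants: 6 (2S)-N-cyclobutylidene-2-(methoxymethyl)pyrrolidin-1-amine; 4 {[(2E)-4-bromo-3-methylbut-2-en-1-yl]oxy}(tert-butyl)diphenylsilane
Product: 8 (2S)-N-[(2S)-2-{(2E)-4-[(tert-butyldiphenylsilyl)oxy]-2-methylbut-2-en-1-yl}cyclobutylidene]-2-(methoxymethyl)pyrrolidin-1-amine, via lithium azaenolate 7 (not isolated)
Conditions: LiN(i-Pr)2, THF, 0 °C; then 4, −100 → −20 °C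
Reagents that add atoms: none
Why: Enders SAMP-hydrazone alkylation, in which the methoxymethyl-chelated lithium azaenolate (its C=C geometry fixed by the ring) should be attacked by the primary allylic bromide in an SN2 reaction on the face dictated by the auxiliary, which by the standard model for SAMP makes C2 of the cyclobutane S.

Step 6
Reactants: 8 (2S)-N-[(2S)-2-{(2E)-4-[(tert-butyldiphenylsilyl)oxy]-2-methylbut-2-en-1-yl}cyclobutylidene]-2-(methoxymethyl)pyrrolidin-1-amine
Product: 9 (2S)-2-{(2E)-4-[(tert-butyldiphenylsilyl)oxy]-2-methylbut-2-en-1-yl}cyclobutan-1-one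
Conditions: sat. aq. (CO2H)2, Et2O, rt
Reagents that add atoms: water, O
Why: Two-phase hydrolysis of the hydrazone with oxalic acid is the standard mild, non-oxidative cleavage and should leave the alkene, the silyl ether and the enolisable α-stereocentre intact while returning the auxiliary to the aqueous layer.

Step 7
Reactants: 9 (2S)-2-{(2E)-4-[(tert-butyldiphenylsilyl)oxy]-2-methylbut-2-en-1-yl}cyclobutan-1-one
Product: 11 (5S)-5-{(2E)-4-[(tert-butyldiphenylsilyl)oxy]-2-methylbut-2-en-1-yl}oxolan-2-one, via Criegee adduct 10 (not isolated)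
Conditions: 30% aq. H2O2, CF3CH2OH, rt
Reagents that add atoms: hydrogen peroxide, OO
Why: Hydrogen peroxide, activated by hydrogen bonding to trifluoroethanol, should add to the strained carbonyl of 9 to give the Criegee adduct 10, in which the substituted ring carbon shifts from carbon to the proximal peroxide oxygen with loss of water. This is a Baeyer–Villiger oxidation, and the closest known reaction type is the conversion of 2-alkylcyclobutanones into γ-substituted γ-butyrolactones. The oxolanone is not closed by a cyclisation but arises by ring expansion of the four-membered ring, the single 1,2-shift forming the C4–O and O–C1 bonds together. No stereocentre is created: the migrating carbon keeps its configuration, so the S centre set in step 5 becomes the lactone CH–O carbon unchanged. The step needs regioselectivity, which the better migratory aptitude of the secondary carbon over the ring CH2 secures, and chemoselectivity for the ketone over the alkene, which rests on strain-driven peroxide addition and on the poor reactivity of neutral H2O2 toward an alkene already deactivated by its allylic oxygen.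

Step 8
Reactants: 11 (5S)-5-{(2E)-4-[(tert-butyldiphenylsilyl)oxy]-2-methylbut-2-en-1-yl}oxolan-2-one
Product: 13 (5S)-5-{(2E)-4-[(tert-butyldiphenylsilyl)oxy]-2-methylbut-2-en-1-yl}-3-[(dimethylamino)methyl]oxolan-2-one (C3 epimers), via lithium lactone enolate 12 (not isolated)
Conditions: LiN(i-Pr)2, THF, −78 °C; then CH2=NMe2+ I−, −78 °C → rt
Reagents that add atoms: dimethylmethylideneammonium iodide (Eschenmoser's salt), C=[N+](C)C.[I-]
Why: Mannich reaction of the lactone lithium enolate with Eschenmoser's salt should aminomethylate C3, the only enolisable position, and the configuration of this new centre does not matter because it becomes sp2 in step 9.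

Step 9
Reactants: 13 (5S)-5-{(2E)-4-[(tert-butyldiphenylsilyl)oxy]-2-methylbut-2-en-1-yl}-3-[(dimethylamino)methyl]oxolan-2-one
Product: 15 (5R)-5-{(2E)-4-[(tert-butyldiphenylsilyl)oxy]-2-methylbut-2-en-1-yl}-3-methylideneoxolan-2-one, via trimethylammonium iodide 14 (not isolated)
Conditions: MeI, THF, rt; then aq. NaHCO3, CH2Cl2, rt
Reagents that add atoms: none
Why: N-Quaternisation followed by base-induced β-elimination of trimethylamine (E1cB, Hofmann type) is the standard second stage of the Eschenmoser α-methylenation of lactones and should give only the exocyclic alkene.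

Step 10
Reactants: 15 (5R)-5-{(2E)-4-[(tert-butyldiphenylsilyl)oxy]-2-methylbut-2-en-1-yl}-3-methylideneoxolan-2-one
Product: 16 (5R)-5-[(2E)-4-hydroxy-2-methylbut-2-en-1-yl]-3-methylideneoxolan-2-one
Conditions: HF·pyridine, THF, 0 °C → rt
Reagents that add atoms: none
Why: Desilylation with HF·pyridine (fluoride-induced Si–O cleavage) is mildly acidic, so the α-methylene lactone should survive where basic fluoride sources might add to it.

Step 11
Reactants: 16 (5R)-5-[(2E)-4-hydroxy-2-methylbut-2-en-1-yl]-3-methylideneoxolan-2-one
Product: 18 (5R)-5-[(2E)-4-bromo-2-methylbut-2-en-1-yl]-3-methylideneoxolan-2-one, via allylic mesylate 17 (not isolated)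
Conditions: MsCl, Et3N, CH2Cl2, −40 °C; then LiBr, THF, 0 °C
Reagents that add atoms: lithium bromide, [Li+].[Br-]
Why: Mesylation followed by SN2 displacement with bromide is the usual phosphine-free way to a primary allylic bromide and should proceed without E/Z isomerisation, the phosphine of an Appel reaction being avoided here because it could add to the enoate.

Step 12
Reactants: 18 (5R)-5-[(2E)-4-bromo-2-methylbut-2-en-1-yl]-3-methylideneoxolan-2-one; 19 7-hydroxy-8-methoxy-2H-chromen-2-one
Product: 20 8-methoxy-7-({(2E)-3-methyl-4-[(2R)-4-methylidene-5-oxooxolan-2-yl]but-2-en-1-yl}oxy)-2H-chromen-2-one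
Conditions: K2CO3, acetone, rt
Reagents that add atoms: none
Why: Williamson ether synthesis, in which the potassium phenoxide should attack the primary allylic bromide by SN2 irreversibly and much faster than it can add, reversibly, to the α-methylene lactone.

Step 13
Reactants: 20 8-methoxy-7-({(2E)-3-methyl-4-[(2R)-4-methylidene-5-oxooxolan-2-yl]but-2-en-1-yl}oxy)-2H-chromen-2-one
Product: 21 8-methoxy-7-({(2R,3R)-3-methyl-3-{[(2S)-4-methylidene-5-oxooxolan-2-yl]methyl}oxiran-2-yl}methoxy)-2H-chromen-2-one
Conditions: D-fructose-derived Shi ketone (cat.), KHSO5 (as 2KHSO5·KHSO4·K2SO4), K2CO3, Bu4NHSO4, MeCN/CH2(OMe)2, aq. Na2B4O7 buffer, 0 °C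
Reagents that add atoms: potassium peroxymonosulfate, [K+].[O-]S(=O)(=O)OO
Why: Shi asymmetric epoxidation, in which the dioxirane generated from the D-fructose-derived ketone should transfer oxygen through a spiro transition state to the face of the E-trisubstituted alkene that leads to the (2R,3R)-epoxide, while this electrophilic oxidant should leave the electron-poor enoate and coumarin double bonds alone.

**Compound list**

1 | 3-methylbut-2-en-1-ol | CC(C)=CCO | starting material
2 | tert-butyl[(3-methylbut-2-en-1-yl)oxy]diphenylsilane | CC(C)=CCO[Si](c1ccccc1)(c1ccccc1)C(C)(C)C | intermediate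
3 | (2E)-4-[(tert-butyldiphenylsilyl)oxy]-2-methylbut-2-en-1-ol | OC/C(C)=C/CO[Si](c1ccccc1)(c1ccccc1)C(C)(C)C | intermediate
4 | {[(2E)-4-bromo-3-methylbut-2-en-1-yl]oxy}(tert-butyl)diphenylsilane | BrC/C(C)=C/CO[Si](c1ccccc1)(c1ccccc1)C(C)(C)C | intermediate
5 | cyclobutanone | O=C1CCC1 | starting material
6 | (2S)-N-cyclobutylidene-2-(methoxymethyl)pyrrolidin-1-amine | COC[C@@H]1CCCN1N=C1CCC1 | intermediate
7 | lithium azaenolate of 6, lithium (cyclobut-1-en-1-yl)[(2S)-2-(methoxymethyl)pyrrolidin-1-yl]azanide (not isolated) | [Li+].COC[C@@H]1CCCN1[N-]C1=CCC1 | intermediate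
8 | (2S)-N-[(2S)-2-{(2E)-4-[(tert-butyldiphenylsilyl)oxy]-2-methylbut-2-en-1-yl}cyclobutylidene]-2-(methoxymethyl)pyrrolidin-1-amine (C=N geometry not defined) | COC[C@@H]1CCCN1N=C1CC[C@H]1C/C(C)=C/CO[Si](c1ccccc1)(c1ccccc1)C(C)(C)C | intermediate
9 | (2S)-2-{(2E)-4-[(tert-butyldiphenylsilyl)oxy]-2-methylbut-2-en-1-yl}cyclobutan-1-one | O=C1CC[C@H]1C/C(C)=C/CO[Si](c1ccccc1)(c1ccccc1)C(C)(C)C | intermediate
10 | (2S)-2-{(2E)-4-[(tert-butyldiphenylsilyl)oxy]-2-methylbut-2-en-1-yl}-1-hydroperoxycyclobutan-1-ol (Criegee adduct, C1 epimers, not isolated) | OOC1(O)CC[C@H]1C/C(C)=C/CO[Si](c1ccccc1)(c1ccccc1)C(C)(C)C | intermediate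
11 | (5S)-5-{(2E)-4-[(tert-butyldiphenylsilyl)oxy]-2-methylbut-2-en-1-yl}oxolan-2-one | O=C1CC[C@@H](C/C(C)=C/CO[Si](c2ccccc2)(c2ccccc2)C(C)(C)C)O1 | intermediate
12 | lithium enolate of 11, lithium (5S)-5-{(2E)-4-[(tert-butyldiphenylsilyl)oxy]-2-methylbut-2-en-1-yl}-4,5-dihydrofuran-2-olate (not isolated) | [Li+].[O-]C1=CC[C@@H](C/C(C)=C/CO[Si](c2ccccc2)(c2ccccc2)C(C)(C)C)O1 | intermediate
13 | (5S)-5-{(2E)-4-[(tert-butyldiphenylsilyl)oxy]-2-methylbut-2-en-1-yl}-3-[(dimethylamino)methyl]oxolan-2-one (C3 epimers) | CN(C)CC1C[C@@H](C/C(C)=C/CO[Si](c2ccccc2)(c2ccccc2)C(C)(C)C)OC1=O | intermediate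
14 | 1-[(5S)-5-{(2E)-4-[(tert-butyldiphenylsilyl)oxy]-2-methylbut-2-en-1-yl}-2-oxooxolan-3-yl]-N,N,N-trimethylmethanaminium iodide (C3 epimers, not isolated) | C[N+](C)(C)CC1C[C@@H](C/C(C)=C/CO[Si](c2ccccc2)(c2ccccc2)C(C)(C)C)OC1=O.[I-] | intermediate
15 | (5R)-5-{(2E)-4-[(tert-butyldiphenylsilyl)oxy]-2-methylbut-2-en-1-yl}-3-methylideneoxolan-2-one | C=C1C[C@@H](C/C(C)=C/CO[Si](c2ccccc2)(c2ccccc2)C(C)(C)C)OC1=O | intermediate
16 | (5R)-5-[(2E)-4-hydroxy-2-methylbut-2-en-1-yl]-3-methylideneoxolan-2-one | C=C1C[C@@H](C/C(C)=C/CO)OC1=O | intermediate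
17 | (2E)-3-methyl-4-[(2R)-4-methylidene-5-oxooxolan-2-yl]but-2-en-1-yl methanesulfonate (not isolated) | C=C1C[C@@H](C/C(C)=C/COS(C)(=O)=O)OC1=O | intermediate
18 | (5R)-5-[(2E)-4-bromo-2-methylbut-2-en-1-yl]-3-methylideneoxolan-2-one | C=C1C[C@@H](C/C(C)=C/CBr)OC1=O | intermediate
19 | 7-hydroxy-8-methoxy-2H-chromen-2-one | Oc1ccc2ccc(=O)oc2c1OC | starting material
20 | 8-methoxy-7-({(2E)-3-methyl-4-[(2R)-4-methylidene-5-oxooxolan-2-yl]but-2-en-1-yl}oxy)-2H-chromen-2-one | C=C1C[C@@H](C/C(C)=C/COc2ccc3ccc(=O)oc3c2OC)OC1=O | intermediate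
21 | 8-methoxy-7-({(2R,3R)-3-methyl-3-{[(2S)-4-methylidene-5-oxooxolan-2-yl]methyl}oxiran-2-yl}methoxy)-2H-chromen-2-one | C=C1C[C@@H](C[C@@]2(C)O[C@@H]2COc2ccc3ccc(=O)oc3c2OC)OC1=O | target

**Step count**

Total: 13 steps. Longest linear sequence: 12 steps (steps 1–3 and 5–13 from 3-methylbut-2-en-1-ol; step 4 prepares the hydrazone in a side branch).

**Steps most likely to fail, with fallbacks**

1. Step 13 (Shi epoxidation). Oxygen transfer to an alkene deactivated by its allylic aryloxy group may be slow. Prolonged exposure to the basic aqueous medium may then degrade the α-methylene lactone, and facial discrimination may be incomplete. The fallback sets out from alcohol 16 and comes back to the route at target 21, replacing steps 11–13 by a reagent-controlled epoxidation of the free allylic alcohol.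
   - Sharpless–Katsuki epoxidation of 16 (Ti(O-i-Pr)4, D-(−)-diethyl tartrate, t-BuOOH, 4 Å molecular sieves, CH2Cl2, −20 °C) should deliver oxygen to the required face of this geraniol-type E-allylic alcohol. The expected product is (5S)-5-{[(2R,3R)-3-(hydroxymethyl)-2-methyloxiran-2-yl]methyl}-3-methylideneoxolan-2-one F1.
   - Tosylation (TsCl, pyridine, 0 °C) should give [(2R,3R)-3-methyl-3-{[(2S)-4-methylidene-5-oxooxolan-2-yl]methyl}oxiran-2-yl]methyl 4-methylbenzenesulfonate F2.
   - Displacement by the phenoxide of 19 (Cs2CO3, DMF, rt) at the primary carbon leaves both epoxide carbons untouched and should give 21.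

2. Step 7 (Baeyer–Villiger ring expansion). The peroxide may also epoxidise the trisubstituted alkene, the ring CH2 may migrate in part to give the isomeric lactone, or peroxide addition may be too slow in the neutral medium. The fallback sets out from cyclobutanone 9 and comes back at lactone 11, forming the same two bonds without any peroxide.
   - Irradiation of 9 (medium-pressure Hg lamp, Pyrex filter, degassed MeOH, rt) should cleave the more substituted acyl–carbon bond. The diradical recloses on oxygen to an oxacarbene with retention at the migrating carbon, and insertion into the O–H bond of methanol should give tert-butyl({(2E)-4-[(2S)-5-methoxyoxolan-2-yl]-3-methylbut-2-en-1-yl}oxy)diphenylsilane F3 as a mixture of anomers.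
   - Jones oxidation of this cyclic acetal (CrO3, H2SO4, acetone, 0 °C) should then give 11.

3. Step 5 (auxiliary-controlled alkylation, with the hydrolysis of step 6). Facial discrimination in the alkylation of the small-ring azaenolate may be incomplete, or the α-stereocentre may partly enolise during hydrazone cleavage; either lowers the enantiomeric purity. The fallback sets out from lactone 11 of insufficient purity and comes back at 11, securing the stereocentre by resolution through covalent diastereomers.
   - Aminolysis with (S)-1-phenylethylamine and AlMe3 (CH2Cl2, rt → 40 °C) should open the lactone to two diastereomeric hydroxy amides. The wanted isomer, (4S,6E)-8-[(tert-butyldiphenylsilyl)oxy]-4-hydroxy-6-methyl-N-[(1S)-1-phenylethyl]oct-6-enamide F4, is separated by chromatography or crystallisation.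
   - Relactonisation (p-TsOH·H2O, toluene, 60 °C) should return stereochemically pure 11.

**Further compounds**

F1 | step 13 | (5S)-5-{[(2R,3R)-3-(hydroxymethyl)-2-methyloxiran-2-yl]methyl}-3-methylideneoxolan-2-one | C=C1C[C@@H](C[C@@]2(C)O[C@@H]2CO)OC1=O
F2 | step 13 | [(2R,3R)-3-methyl-3-{[(2S)-4-methylidene-5-oxooxolan-2-yl]methyl}oxiran-2-yl]methyl 4-methylbenzenesulfonate | C=C1C[C@@H](C[C@@]2(C)O[C@@H]2COS(=O)(=O)c2ccc(C)cc2)OC1=O
F3 | step 7 | tert-butyl({(2E)-4-[(2S)-5-methoxyoxolan-2-yl]-3-methylbut-2-en-1-yl}oxy)diphenylsilane (anomer mixture) | COC1CC[C@@H](C/C(C)=C/CO[Si](c2ccccc2)(c2ccccc2)C(C)(C)C)O1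
F4 | step 5 | (4S,6E)-8-[(tert-butyldiphenylsilyl)oxy]-4-hydroxy-6-methyl-N-[(1S)-1-phenylethyl]oct-6-enamide | C[C@H](NC(=O)CC[C@H](O)C/C(C)=C/CO[Si](c1ccccc1)(c1ccccc1)C(C)(C)C)c1ccccc1
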